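A direct plan would grow the chain one ring at a time from the phloroglucinol end.
Each ether would come from SNAr of a methylated phenoxide on a fluorobenzaldehyde, 2,4,6-trifluorobenzaldehyde A1 for rings B and D and 6-fluoro-2,3,4-trimethoxybenzaldehyde A2 for ring C; each formyl group would then be cut out to the next phenol by Baeyer–Villiger oxidation, and BBr3 would cleave all methyl ethers of pentamer phenol A4 at the end.
Its weakest steps would be these.
(a) The SNAr that brings in ring C: a di-ortho-substituted phenoxide would have to attack the trioxygenated, weakly activated fluoride A2 at high temperature.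
(b) The substitution of only one of the two equivalent fluorides of tetraaryl aldehyde A3: a differentiation by stoichiometry alone, on advanced material.
(c) The twelvefold demethylation of A4: all twelve ethers must fall without loss of the air-sensitive, pentaoxygenated ring C.
Four formyl-to-hydroxyl excisions would in addition spend steps without adding skeleton.

**Plan of the new route**
Ring C (C1 bears O–ring B, C2 is its only C–H, C3–C5 bear OH, C6 bears O–ring D) is not bought as a benzene; the retrosynthesis cuts its C1–C6 and C2–C3 bonds.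
C3–C6 with their four oxygens are the C4O4 skeleton of squaric acid, and C1(O–ring B)–C2(H) is an aryl ethynyl ether; this mapping of five contiguous C–O carbons and one C–H is what makes the key step possible.
Rings A, B, D and E come from commercial benzenes; the A–O–B and D–O–E ethers are made first, each by a copper-mediated O-arylation with one unhindered partner.
Ring C arises last, in a benzannulation that also joins the AB half (ynol ether 14) to the DE half (cyclobutenone 29).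
Both ether bonds at ring C are formed on non-aromatic carbons (phenoxide plus dichloroacetylene; phenoxide plus squaric chloride), so no SNAr on an electron-rich ring and no choice between equivalent leaving groups occurs.
All hydroxyls travel as benzyl ethers or a diphenylmethylene ketal and are freed by one hydrogenolysis, so no Lewis-acid demethylation is needed.

Key step: step 15

Remark: 1, 5, 15 and 25 are taken as commercial; Bn = benzyl, ArAB = 2,6-bis(benzyloxy)-4-[2,4,6-tris(benzyloxy)phenoxy]phenyl, ArDE = 2,2-diphenyl-7-[3,4,5-tris(benzyloxy)phenoxy]-1,3-benzodioxol-5-yl; the stereocentres of 28, 29, 31 and 33 are racemic and vanish on aromatisation.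

Step 1
Reactants: 1 1,3,5-tris(benzyloxy)benzene
Product: 4 2,4,6-tris(benzyloxy)phenol, via aryllithium 2 (not isolated), via dimethyl arylboronate 3 (not isolated)
Conditions: n-BuLi, THF, 0 °C; B(OMe)3, −78 °C → rt; 30% aq. H2O2, 0 °C
Reagents that add atoms: hydrogen peroxide, OO
Why: Directed ortho-metalation at a ring C–H flanked by two benzyloxy groups (all three ring positions are equivalent), borylation and oxidative aryl migration from boron to oxygen should give the ring A phenol in one pot, the lithium methoxide set free serving as base for the peroxide step.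

Step 2
Reactants: 5 1,3-bis(benzyloxy)benzene
Product: 8 2,6-bis(benzyloxy)phenol, via aryllithium 6 (not isolated), via dimethyl arylboronate 7 (not isolated)
Conditions: n-BuLi, THF, 0 °C; B(OMe)3, −78 °C → rt; 30% aq. H2O2, 0 °C
Reagents that add atoms: hydrogen peroxide, OO
Why: Directed ortho-metalation removes the C2–H between the two benzyloxy groups, the most acidic ring position, and borylation–oxidation turns it into the future B4 oxygen.

Step 3
Reactants: 8 2,6-bis(benzyloxy)phenol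
Product: 9 2,6-bis(benzyloxy)-4-bromophenol
Conditions: NBS (1.0 equiv), MeCN, −20 → 0 °C
Reagents that add atoms: N-bromosuccinimide, O=C1CCC(=O)N1Br
Why: Electrophilic aromatic bromination should go para to the free hydroxyl, the strongest activating group, since both ortho positions are occupied.

Step 4
Reactants: 9 2,6-bis(benzyloxy)-4-bromophenol
Product: 10 1,3-bis(benzyloxy)-5-bromo-2-{[(E)-1,2-dichloroethenyl]oxy}benzene
Conditions: trichloroethylene (2 equiv), K2CO3, DMF, 70 °C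
Reagents that add atoms: trichloroethylene, ClC=C(Cl)Cl
Why: Base-induced loss of HCl from trichloroethylene gives dichloroacetylene, to which the phenoxide adds in anti fashion (vinylic substitution by elimination–addition); the hindered oxygen meets a slender sp carbon, and the dichlorovinyl ether also masks the phenol for step 5.

Step 5
Reactants: 4 2,4,6-tris(benzyloxy)phenol; 10 1,3-bis(benzyloxy)-5-bromo-2-{[(E)-1,2-dichloroethenyl]oxy}benzene
Product: 11 1,3,5-tris(benzyloxy)-2-(3,5-bis(benzyloxy)-4-{[(E)-1,2-dichloroethenyl]oxy}phenoxy)benzene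
Conditions: CuI (10 mol %), picolinic acid (20 mol %), K3PO4, DMSO, 90 °C, Ar
Reagents that add atoms: none
Why: Ullmann-type copper-catalysed O-arylation with a ligand suited to di-ortho-substituted phenols should join hindered phenol 4 to the unhindered C–Br of 10 (A–O–B bond), the vinylic C–Cl bonds being far less reactive towards the copper catalyst than the aryl bromide.

Step 6
Reactants: 11 1,3,5-tris(benzyloxy)-2-(3,5-bis(benzyloxy)-4-{[(E)-1,2-dichloroethenyl]oxy}phenoxy)benzene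
Product: 14 1,3,5-tris(benzyloxy)-2-[3,5-bis(benzyloxy)-4-(ethynyloxy)phenoxy]benzene (ArAB–O–C≡CH), via chloroethynyl ether 12 (not isolated), via lithium acetylide 13 (not isolated)
Conditions: n-BuLi (2.3 equiv), THF, −78 → −40 °C; H2O, −78 °C; used at once
Reagents that add atoms: none
Why: Dehydrochlorination to the chloroalkynyl ether and chlorine–lithium exchange (the standard dichlorovinyl ether route to ynol ethers) give the lithium aryloxyacetylide, which is protonated to the terminal ynol ether; the two ortho benzyloxy groups shield the electron-rich triple bond.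

Step 7
Reactants: 15 5-bromobenzene-1,2,3-triol
Product: 16 6-bromo-2,2-diphenyl-1,3-benzodioxol-4-ol
Conditions: Ph2CCl2 (1.1 equiv), neat, 170 °C
Reagents that add atoms: dichlorodiphenylmethane, ClC(Cl)(c1ccccc1)c1ccccc1
Why: Ketalisation of two adjacent hydroxyls forms the five-membered benzodioxole; both possible outcomes are identical by symmetry, and exactly one outer hydroxyl (the future D5 oxygen) stays free.

Step 8
Reactants: 15 5-bromobenzene-1,2,3-triol
Product: 17 1,2,3-tris(benzyloxy)-5-bromobenzene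
Conditions: BnBr (3.3 equiv), K2CO3, DMF, 60 °C
Reagents that add atoms: benzyl bromide, BrCc1ccccc1
Why: Williamson ether synthesis on all three phenoxides.

Step 9
Reactants: 17 1,2,3-tris(benzyloxy)-5-bromobenzene
Product: 20 [3,4,5-tris(benzyloxy)phenyl]boronic acid, via aryllithium 18 (not isolated), via diisopropyl arylboronate 19 (not isolated)
Conditions: n-BuLi, THF, −78 °C; B(Oi-Pr)3, −78 °C → rt; 1 M HCl
Reagents that add atoms: triisopropyl borate, CC(C)OB(OC(C)C)OC(C)C; water, O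
Why: Bromine–lithium exchange at −78 °C outruns any benzylic deprotonation, and borylation and hydrolysis give the ring E boronic acid.

Step 10
Reactants: 16 6-bromo-2,2-diphenyl-1,3-benzodioxol-4-ol; 20 [3,4,5-tris(benzyloxy)phenyl]boronic acid
Product: 21 6-bromo-2,2-diphenyl-4-[3,4,5-tris(benzyloxy)phenoxy]-1,3-benzodioxole
Conditions: Cu(OAc)2 (20 mol %), pyridine, 4 Å MS, CH2Cl2, O2 (1 atm), rt
Reagents that add atoms: none
Why: Chan–Lam oxidative O-arylation joins the phenol of 16 to the unhindered boronic acid at room temperature (D–O–E bond); the aryl bromide is inert under these conditions and is kept for step 11.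

Step 11
Reactants: 21 6-bromo-2,2-diphenyl-4-[3,4,5-tris(benzyloxy)phenoxy]-1,3-benzodioxole
Product: 24 2,2-diphenyl-7-[3,4,5-tris(benzyloxy)phenoxy]-1,3-benzodioxol-5-ol (ArDE–OH), via aryllithium 22 (not isolated), via dimethyl arylboronate 23 (not isolated)
Conditions: n-BuLi, THF, −78 °C; B(OMe)3, −78 °C → rt; 30% aq. H2O2, 0 °C
Reagents that add atoms: hydrogen peroxide, OO
Why: Bromine–lithium exchange, borylation and boronate oxidation replace Br by OH at the same carbon (the future D1 oxygen); the ketal and benzyl ethers tolerate the short low-temperature lithiation.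

Step 12
Reactants: 24 2,2-diphenyl-7-[3,4,5-tris(benzyloxy)phenoxy]-1,3-benzodioxol-5-ol; 25 3,4-dichlorocyclobut-3-ene-1,2-dione
Product: 27 3-(benzyloxy)-4-(ArDE-oxy)cyclobut-3-ene-1,2-dione, via benzyl squarate chloride 26 (not isolated)
Conditions: 25 (1.2 equiv), BnOH (1.2 equiv), CH2Cl2, 0 °C → rt, Ar purge; then 24 (1.0 equiv), i-Pr2NEt, −40 → 0 °C
Reagents that add atoms: benzyl alcohol, OCc1ccccc1
Why: Two successive addition–eliminations on the vinylogous acid chloride: benzyl alcohol gives the ester chloride, whose remaining C–Cl is displaced by the phenoxide of 24; chloride leaves far more readily than benzyloxide, so the first ether is not exchanged.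

Step 13
Reactants: 27 3-(benzyloxy)-4-(ArDE-oxy)cyclobut-3-ene-1,2-dione
Product: 28 rac-3-(benzyloxy)-4-hydroxy-2-(ArDE-oxy)cyclobut-2-en-1-one
Conditions: LiAlH(Ot-Bu)3 (1.05 equiv), THF, −78 °C; aq. NH4Cl
Reagents that add atoms: none
Why: 1,2-Reduction of one squarate carbonyl, as in the preparation of 4-hydroxycyclobutenones from squaric esters; the carbonyl next to the benzyloxy-bearing carbon is conjugated through the ring double bond with the weakly donating aryloxy oxygen (a vinylogous aryl ester) and should therefore be the more electrophilic, which leaves the ketone beside the aryloxy carbon; the new stereocentre is racemic and is lost in step 15.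

Step 14
Reactants: 28 rac-3-(benzyloxy)-4-hydroxy-2-(ArDE-oxy)cyclobut-2-en-1-one
Product: 29 rac-3,4-bis(benzyloxy)-2-(ArDE-oxy)cyclobut-2-en-1-one
Conditions: BnBr (2 equiv), Ag2O (1.5 equiv), 4 Å MS, CH2Cl2, rt, dark
Reagents that add atoms: benzyl bromide, BrCc1ccccc1
Why: Silver oxide-mediated O-benzylation under neutral conditions protects the secondary hydroxyl of the acid- and base-sensitive hydroxycyclobutenone, which would otherwise divert the vinylketene of step 15 to a butenolide.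

Step 15
Reactants: 29 rac-3,4-bis(benzyloxy)-2-(ArDE-oxy)cyclobut-2-en-1-one; 14 1,3,5-tris(benzyloxy)-2-[3,5-bis(benzyloxy)-4-(ethynyloxy)phenoxy]benzene
Product: 34 2,3-bis(benzyloxy)-5-(ArAB-oxy)-4-(ArDE-oxy)phenol, via vinylketene 30 (not isolated), via vinylcyclobutenone 31 (not isolated), via dienylketene 32 (not isolated), via cyclohexadienone 33 (not isolated)
Conditions: 29 (1.3 equiv), 14 (1.0 equiv), toluene (0.1 M), 100 °C, Ar; then K2CO3, MeOH–THF, rt
Reagents that add atoms: none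
Why: Danheiser benzannulation: thermal 4π-electrocyclic opening of 29 (the C4 benzyloxy donor rotates outward) gives vinylketene 30, whose ketene C=C adds ynol ether 14 in a (2+2) cycloaddition, the nucleophilic terminal CH carbon bonding to the ketene carbonyl carbon and the oxygen-bearing alkyne carbon to the aryloxy-bearing ketene carbon, to give 4-vinylcyclobutenone 31. A second 4π opening (aryloxy outward, vinyl inward) gives dienylketene 32, which closes ring C by 6π-electrocyclisation (bond C3–C4) to cyclohexadienone 33 and tautomerises to the phenol. The closest known reaction type is the cyclobutenone–alkoxyacetylene benzannulation that gives resorcinol monoethers. No stereocentre remains, since the racemic centres of 29, 31 and 33 are destroyed on aromatisation. The regiochemistry that the step needs is fixed by the polarity of ynol ether and ketene and not by sterics: the ketene carbon becomes C3 (free OH), the alkyne CH becomes C2, the alkyne C–O carbon becomes C1 (O–ring B), and C2, C3 and C4 of 29 become C6 (O–ring D), C5 and C4. Both diaryl ether oxygens of ring C are thus in place before the ring exists, the two halves are joined in the same operation, and no by-product is formed; the carbonate treatment only cleaves any aryl ester formed by ketene capture of the product phenol.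

Step 16
Reactants: 34 2,3-bis(benzyloxy)-5-(ArAB-oxy)-4-(ArDE-oxy)phenol
Product: 35 2-[4-[2-[3,4-dihydroxy-5-(3,4,5-trihydroxyphenoxy)phenoxy]-3,4,5-trihydroxyphenoxy]-3,5-dihydroxyphenoxy]benzene-1,3,5-triol (CNP0154768.0)
Conditions: H2 (3 bar), Pd(OH)2/C, THF–MeOH (1:1), rt; filtration under Ar; Sephadex LH-20, degassed MeOH
Reagents that add atoms: none
Why: Hydrogenolysis cleaves the ten benzyl ethers and the diphenylmethylene ketal (all benzylic C–O bonds) under neutral, reducing conditions that leave the four diaryl ether bonds intact and protect the polyphenol from air oxidation.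

**Compound list**
1 | 1,3,5-tris(benzyloxy)benzene | c1ccccc1COc1cc(OCc2ccccc2)cc(OCc2ccccc2)c1 | starting material
2 | [2,4,6-tris(benzyloxy)phenyl]lithium | [Li]c1c(OCc2ccccc2)cc(OCc2ccccc2)cc1OCc1ccccc1 | intermediate
3 | dimethyl [2,4,6-tris(benzyloxy)phenyl]boronate | COB(OC)c1c(OCc2ccccc2)cc(OCc2ccccc2)cc1OCc1ccccc1 | intermediate
4 | 2,4,6-tris(benzyloxy)phenol | Oc1c(OCc2ccccc2)cc(OCc2ccccc2)cc1OCc1ccccc1 | intermediate
5 | 1,3-bis(benzyloxy)benzene | c1ccccc1COc1cccc(OCc2ccccc2)c1 | starting material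
6 | [2,6-bis(benzyloxy)phenyl]lithium | [Li]c1c(OCc2ccccc2)cccc1OCc1ccccc1 | intermediate
7 | dimethyl [2,6-bis(benzyloxy)phenyl]boronate | COB(OC)c1c(OCc2ccccc2)cccc1OCc1ccccc1 | intermediate
8 | 2,6-bis(benzyloxy)phenol | Oc1c(OCc2ccccc2)cccc1OCc1ccccc1 | intermediate
9 | 2,6-bis(benzyloxy)-4-bromophenol | Oc1c(OCc2ccccc2)cc(Br)cc1OCc1ccccc1 | intermediate
10 | 1,3-bis(benzyloxy)-5-bromo-2-{[(E)-1,2-dichloroethenyl]oxy}benzene | Cl/C=C(Cl)\Oc1c(OCc2ccccc2)cc(Br)cc1OCc1ccccc1 | intermediate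
11 | 1,3,5-tris(benzyloxy)-2-(3,5-bis(benzyloxy)-4-{[(E)-1,2-dichloroethenyl]oxy}phenoxy)benzene | Cl/C=C(Cl)\Oc1c(OCc2ccccc2)cc(Oc2c(OCc3ccccc3)cc(OCc3ccccc3)cc2OCc2ccccc2)cc1OCc1ccccc1 | intermediate
12 | 1,3,5-tris(benzyloxy)-2-{3,5-bis(benzyloxy)-4-[(chloroethynyl)oxy]phenoxy}benzene | ClC#COc1c(OCc2ccccc2)cc(Oc2c(OCc3ccccc3)cc(OCc3ccccc3)cc2OCc2ccccc2)cc1OCc1ccccc1 | intermediate
13 | lithium (ArAB-oxy)acetylide | [Li]C#COc1c(OCc2ccccc2)cc(Oc2c(OCc3ccccc3)cc(OCc3ccccc3)cc2OCc2ccccc2)cc1OCc1ccccc1 | intermediate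
14 | 1,3,5-tris(benzyloxy)-2-[3,5-bis(benzyloxy)-4-(ethynyloxy)phenoxy]benzene | C#COc1c(OCc2ccccc2)cc(Oc2c(OCc3ccccc3)cc(OCc3ccccc3)cc2OCc2ccccc2)cc1OCc1ccccc1 | intermediate
15 | 5-bromobenzene-1,2,3-triol | Oc1cc(Br)cc(O)c1O | starting material
16 | 6-bromo-2,2-diphenyl-1,3-benzodioxol-4-ol | Oc1cc(Br)cc2OC(c3ccccc3)(c3ccccc3)Oc12 | intermediate
17 | 1,2,3-tris(benzyloxy)-5-bromobenzene | Brc1cc(OCc2ccccc2)c(OCc2ccccc2)c(OCc2ccccc2)c1 | intermediate
18 | [3,4,5-tris(benzyloxy)phenyl]lithium | [Li]c1cc(OCc2ccccc2)c(OCc2ccccc2)c(OCc2ccccc2)c1 | intermediate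
19 | diisopropyl [3,4,5-tris(benzyloxy)phenyl]boronate | CC(C)OB(OC(C)C)c1cc(OCc2ccccc2)c(OCc2ccccc2)c(OCc2ccccc2)c1 | intermediate
20 | [3,4,5-tris(benzyloxy)phenyl]boronic acid | OB(O)c1cc(OCc2ccccc2)c(OCc2ccccc2)c(OCc2ccccc2)c1 | intermediate
21 | 6-bromo-2,2-diphenyl-4-[3,4,5-tris(benzyloxy)phenoxy]-1,3-benzodioxole | Brc1cc(Oc2cc(OCc3ccccc3)c(OCc3ccccc3)c(OCc3ccccc3)c2)c2OC(c3ccccc3)(c3ccccc3)Oc2c1 | intermediate
22 | {2,2-diphenyl-7-[3,4,5-tris(benzyloxy)phenoxy]-1,3-benzodioxol-5-yl}lithium | [Li]c1cc(Oc2cc(OCc3ccccc3)c(OCc3ccccc3)c(OCc3ccccc3)c2)c2OC(c3ccccc3)(c3ccccc3)Oc2c1 | intermediate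
23 | dimethyl {2,2-diphenyl-7-[3,4,5-tris(benzyloxy)phenoxy]-1,3-benzodioxol-5-yl}boronate | COB(OC)c1cc(Oc2cc(OCc3ccccc3)c(OCc3ccccc3)c(OCc3ccccc3)c2)c2OC(c3ccccc3)(c3ccccc3)Oc2c1 | intermediate
24 | 2,2-diphenyl-7-[3,4,5-tris(benzyloxy)phenoxy]-1,3-benzodioxol-5-ol | Oc1cc(Oc2cc(OCc3ccccc3)c(OCc3ccccc3)c(OCc3ccccc3)c2)c2OC(c3ccccc3)(c3ccccc3)Oc2c1 | intermediate
25 | 3,4-dichlorocyclobut-3-ene-1,2-dione (squaric acid dichloride) | O=C1C(=O)C(Cl)=C1Cl | starting material
26 | 3-(benzyloxy)-4-chlorocyclobut-3-ene-1,2-dione | O=C1C(=O)C(OCc2ccccc2)=C1Cl | intermediate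
27 | 3-(benzyloxy)-4-(ArDE-oxy)cyclobut-3-ene-1,2-dione | O=C1C(=O)C(OCc2ccccc2)=C1Oc1cc(Oc2cc(OCc3ccccc3)c(OCc3ccccc3)c(OCc3ccccc3)c2)c2OC(c3ccccc3)(c3ccccc3)Oc2c1 | intermediate
28 | rac-3-(benzyloxy)-4-hydroxy-2-(ArDE-oxy)cyclobut-2-en-1-one | O=C1C(O)C(OCc2ccccc2)=C1Oc1cc(Oc2cc(OCc3ccccc3)c(OCc3ccccc3)c(OCc3ccccc3)c2)c2OC(c3ccccc3)(c3ccccc3)Oc2c1 | intermediate
29 | rac-3,4-bis(benzyloxy)-2-(ArDE-oxy)cyclobut-2-en-1-one | O=C1C(OCc2ccccc2)C(OCc2ccccc2)=C1Oc1cc(Oc2cc(OCc3ccccc3)c(OCc3ccccc3)c(OCc3ccccc3)c2)c2OC(c3ccccc3)(c3ccccc3)Oc2c1 | intermediate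
30 | (3Z)-3,4-bis(benzyloxy)-2-(ArDE-oxy)buta-1,3-dien-1-one | O=C=C(Oc1cc(Oc2cc(OCc3ccccc3)c(OCc3ccccc3)c(OCc3ccccc3)c2)c2OC(c3ccccc3)(c3ccccc3)Oc2c1)/C(OCc1ccccc1)=C/OCc1ccccc1 | intermediate
31 | rac-4-[(Z)-1,2-bis(benzyloxy)ethenyl]-3-(ArAB-oxy)-4-(ArDE-oxy)cyclobut-2-en-1-one | O=C1C=C(Oc2c(OCc3ccccc3)cc(Oc3c(OCc4ccccc4)cc(OCc4ccccc4)cc3OCc3ccccc3)cc2OCc2ccccc2)C1(Oc2cc(Oc3cc(OCc4ccccc4)c(OCc4ccccc4)c(OCc4ccccc4)c3)c3OC(c4ccccc4)(c4ccccc4)Oc3c2)/C(OCc2ccccc2)=C/OCc2ccccc2 | intermediate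
32 | (3Z,5Z)-5,6-bis(benzyloxy)-3-(ArAB-oxy)-4-(ArDE-oxy)hexa-1,3,5-trien-1-one | O=C=C/C(Oc1c(OCc2ccccc2)cc(Oc2c(OCc3ccccc3)cc(OCc3ccccc3)cc2OCc2ccccc2)cc1OCc1ccccc1)=C(Oc1cc(Oc2cc(OCc3ccccc3)c(OCc3ccccc3)c(OCc3ccccc3)c2)c2OC(c3ccccc3)(c3ccccc3)Oc2c1)\C(OCc1ccccc1)=C\OCc1ccccc1 | intermediate
33 | rac-5,6-bis(benzyloxy)-3-(ArAB-oxy)-4-(ArDE-oxy)cyclohexa-2,4-dien-1-one | O=C1C=C(Oc2c(OCc3ccccc3)cc(Oc3c(OCc4ccccc4)cc(OCc4ccccc4)cc3OCc3ccccc3)cc2OCc2ccccc2)C(Oc2cc(Oc3cc(OCc4ccccc4)c(OCc4ccccc4)c(OCc4ccccc4)c3)c3OC(c4ccccc4)(c4ccccc4)Oc3c2)=C(OCc2ccccc2)C1OCc1ccccc1 | intermediate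
34 | 2,3-bis(benzyloxy)-5-(ArAB-oxy)-4-(ArDE-oxy)phenol | Oc1cc(Oc2c(OCc3ccccc3)cc(Oc3c(OCc4ccccc4)cc(OCc4ccccc4)cc3OCc3ccccc3)cc2OCc2ccccc2)c(Oc2cc(Oc3cc(OCc4ccccc4)c(OCc4ccccc4)c(OCc4ccccc4)c3)c3OC(c4ccccc4)(c4ccccc4)Oc3c2)c(OCc2ccccc2)c1OCc1ccccc1 | intermediate
35 | 2-[4-[2-[3,4-dihydroxy-5-(3,4,5-trihydroxyphenoxy)phenoxy]-3,4,5-trihydroxyphenoxy]-3,5-dihydroxyphenoxy]benzene-1,3,5-triol (achiral, C30H22O17) | Oc1cc(O)c(Oc2cc(O)c(Oc3cc(O)c(O)c(O)c3Oc3cc(O)c(O)c(Oc4cc(O)c(O)c(O)c4)c3)c(O)c2)c(O)c1 | target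

**Step count and risks**
Total step count: 16. Longest linear sequence: 9 steps (steps 8, 9, 10, 11, 12, 13, 14, 15, 16).

Steps most likely to fail:

1. Step 15. Dimerisation of the vinylketene, or its capture by the product phenol, may outpace cycloaddition to the shielded aryl ynol ether, and the ynol ether may polymerise at 100 °C.
Fallback, setting out from 11 and coming back at 35: lithium acetylide 13, made from 11 as in step 6 but not quenched, would be added at −78 °C to dibenzyl squarate F1 (from 25, two equivalents of BnOH and i-Pr2NEt) to give 4-alkynyl-4-hydroxycyclobutenone F2. F1 is symmetrical, so no carbonyl has to be told from the other. Ag2O and BnBr would give benzyl ether F3, and semihydrogenation (H2, Pd/CaCO3 poisoned with Pb(OAc)2, quinoline) the (Z)-enol ether F4. Thermolysis in xylene at 140 °C (4π opening with benzyloxy outward, 6π closure, tautomerisation) would give ring C phenol F5, whose free hydroxyl is the C6 oxygen. Copper-catalysed O-arylation of F5 with bromide 21 (CuI, picolinic acid, K3PO4, DMSO, 100 °C) would give the fully protected pentamer F6, which hydrogenolysis as in step 16 would convert into 35.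

2. Step 13. Hydride delivery may not discriminate between the two squarate carbonyls, or may occur in conjugate fashion with loss of aryloxide.
Fallback, setting out from 24 and coming back at 30 (and so at 34): 24 would be alkylated with ethyl bromoacetate (K2CO3, DMF) to ethyl aryloxyacetate F7. Claisen acylation of its lithium enolate (LiN(SiMe3)2, THF, −78 °C) with benzyloxyacetyl chloride would give β-keto ester F8, O-benzylation (BnBr, Cs2CO3, DMF) enol ether F9, saponification (LiOH, THF–H2O) acid F10, and (COCl)2 acid chloride F11. 1,4-Dehydrochlorination of F11 with Et3N in toluene at 80 °C in the presence of 14 would generate vinylketene 30 directly. The aryloxy group is then fixed on the ketene α-carbon by C–C bond construction, and the cascade of step 15 leads on to 34.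

3. Step 5. The dichlorovinyl ether may lose HCl or undergo copper insertion at a vinylic C–Cl bond under the basic coupling conditions.
Fallback, setting out from 9 and coming back at 11: 9 would be protected as methoxymethyl ether F12 (MOMCl, i-Pr2NEt, CH2Cl2) and coupled with 4 under the conditions of step 5 to give diaryl ether F13. HCl in MeOH would unmask the AB phenol F14, which would only then be treated with trichloroethylene and K2CO3 as in step 4 to return to 11.

**Further compounds**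
F1 | step 15 | 3,4-bis(benzyloxy)cyclobut-3-ene-1,2-dione (dibenzyl squarate) | O=C1C(=O)C(OCc2ccccc2)=C1OCc1ccccc1
F2 | step 15 | rac-2,3-bis(benzyloxy)-4-hydroxy-4-[(ArAB-oxy)ethynyl]cyclobut-2-en-1-one | O=C1C(OCc2ccccc2)=C(OCc2ccccc2)C1(O)C#COc1c(OCc2ccccc2)cc(Oc2c(OCc3ccccc3)cc(OCc3ccccc3)cc2OCc2ccccc2)cc1OCc1ccccc1
F3 | step 15 | rac-2,3,4-tris(benzyloxy)-4-[(ArAB-oxy)ethynyl]cyclobut-2-en-1-one | O=C1C(OCc2ccccc2)=C(OCc2ccccc2)C1(OCc2ccccc2)C#COc1c(OCc2ccccc2)cc(Oc2c(OCc3ccccc3)cc(OCc3ccccc3)cc2OCc2ccccc2)cc1OCc1ccccc1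
F4 | step 15 | rac-2,3,4-tris(benzyloxy)-4-[(Z)-2-(ArAB-oxy)ethenyl]cyclobut-2-en-1-one | O=C1C(OCc2ccccc2)=C(OCc2ccccc2)C1(OCc2ccccc2)/C=C\Oc1c(OCc2ccccc2)cc(Oc2c(OCc3ccccc3)cc(OCc3ccccc3)cc2OCc2ccccc2)cc1OCc1ccccc1
F5 | step 15 | 2,3,4-tris(benzyloxy)-6-(ArAB-oxy)phenol | Oc1c(Oc2c(OCc3ccccc3)cc(Oc3c(OCc4ccccc4)cc(OCc4ccccc4)cc3OCc3ccccc3)cc2OCc2ccccc2)cc(OCc2ccccc2)c(OCc2ccccc2)c1OCc1ccccc1
F6 | step 15 | 1,2,3-tris(benzyloxy)-5-(ArAB-oxy)-4-(ArDE-oxy)benzene | O(c1cc(Oc2cc(OCc3ccccc3)c(OCc3ccccc3)c(OCc3ccccc3)c2)c2OC(c3ccccc3)(c3ccccc3)Oc2c1)c1c(Oc2c(OCc3ccccc3)cc(Oc3c(OCc4ccccc4)cc(OCc4ccccc4)cc3OCc3ccccc3)cc2OCc2ccccc2)cc(OCc2ccccc2)c(OCc2ccccc2)c1OCc1ccccc1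
F7 | step 13 | ethyl 2-(ArDE-oxy)acetate | CCOC(=O)COc1cc(Oc2cc(OCc3ccccc3)c(OCc3ccccc3)c(OCc3ccccc3)c2)c2OC(c3ccccc3)(c3ccccc3)Oc2c1
F8 | step 13 | ethyl rac-4-(benzyloxy)-3-oxo-2-(ArDE-oxy)butanoate | CCOC(=O)C(Oc1cc(Oc2cc(OCc3ccccc3)c(OCc3ccccc3)c(OCc3ccccc3)c2)c2OC(c3ccccc3)(c3ccccc3)Oc2c1)C(=O)COCc1ccccc1
F9 | step 13 | ethyl 3,4-bis(benzyloxy)-2-(ArDE-oxy)but-2-enoate (E/Z mixture) | CCOC(=O)C(Oc1cc(Oc2cc(OCc3ccccc3)c(OCc3ccccc3)c(OCc3ccccc3)c2)c2OC(c3ccccc3)(c3ccccc3)Oc2c1)=C(OCc1ccccc1)COCc1ccccc1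
F10 | step 13 | 3,4-bis(benzyloxy)-2-(ArDE-oxy)but-2-enoic acid (E/Z mixture) | OC(=O)C(Oc1cc(Oc2cc(OCc3ccccc3)c(OCc3ccccc3)c(OCc3ccccc3)c2)c2OC(c3ccccc3)(c3ccccc3)Oc2c1)=C(OCc1ccccc1)COCc1ccccc1
F11 | step 13 | 3,4-bis(benzyloxy)-2-(ArDE-oxy)but-2-enoyl chloride (E/Z mixture) | ClC(=O)C(Oc1cc(Oc2cc(OCc3ccccc3)c(OCc3ccccc3)c(OCc3ccccc3)c2)c2OC(c3ccccc3)(c3ccccc3)Oc2c1)=C(OCc1ccccc1)COCc1ccccc1
F12 | step 5 | 1,3-bis(benzyloxy)-5-bromo-2-(methoxymethoxy)benzene | COCOc1c(OCc2ccccc2)cc(Br)cc1OCc1ccccc1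
F13 | step 5 | 1,3,5-tris(benzyloxy)-2-[3,5-bis(benzyloxy)-4-(methoxymethoxy)phenoxy]benzene | COCOc1c(OCc2ccccc2)cc(Oc2c(OCc3ccccc3)cc(OCc3ccccc3)cc2OCc2ccccc2)cc1OCc1ccccc1
F14 | step 5 | 2,6-bis(benzyloxy)-4-[2,4,6-tris(benzyloxy)phenoxy]phenol | Oc1c(OCc2ccccc2)cc(Oc2c(OCc3ccccc3)cc(OCc3ccccc3)cc2OCc2ccccc2)cc1OCc1ccccc1
A1 | direct plan | 2,4,6-trifluorobenzaldehyde | O=Cc1c(F)cc(F)cc1F
A2 | direct plan | 6-fluoro-2,3,4-trimethoxybenzaldehyde | COc1cc(F)c(C=O)c(OC)c1OC
A3 | direct plan | 4-{6-[2,6-dimethoxy-4-(2,4,6-trimethoxyphenoxy)phenoxy]-2,3,4-trimethoxyphenoxy}-2,6-difluorobenzaldehyde | COc1cc(OC)c(Oc2cc(OC)c(Oc3cc(OC)c(OC)c(OC)c3Oc3cc(F)c(C=O)c(F)c3)c(OC)c2)c(OC)c1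
A4 | direct plan | 4-{6-[2,6-dimethoxy-4-(2,4,6-trimethoxyphenoxy)phenoxy]-2,3,4-trimethoxyphenoxy}-2-methoxy-6-(3,4,5-trimethoxyphenoxy)phenol | COc1cc(OC)c(Oc2cc(OC)c(Oc3cc(OC)c(OC)c(OC)c3Oc3cc(OC)c(O)c(Oc4cc(OC)c(OC)c(OC)c4)c3)c(OC)c2)c(OC)c1
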